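**Retrosynthetic overview**
1. The strategy rests on the ring itself, numbered C1(=O)–C2(OH)–C3(chain)–C4(=O)–C5(OH)–C6(H). In its tetraketo tautomer it is two vicinal dicarbonyl pairs (C1/C2 and C4/C5) bridged by C3 and C6. Cutting C3–C4 and C5–C6 gives a 2,3-diketone (C6–C1–C2–C3 plus chain) and an oxalyl unit (C4–C5).
2. The diketone, (E)-tricos-18-ene-2,3-dione, comes from its 2,2-dimethyl ketal, made by acylating a C20 Grignard reagent with the Weinreb amide of pyruvic acid dimethyl ketal.
3. The C20 bromide comes from a copper-catalysed sp3–sp3 coupling of a C14 Grignard reagent with 1,6-dibromohexane. The C14 unit is myristelaidic acid, which supplies the E-alkene ready-made.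
4. Ring order: the only ring is formed last, directly at the dihydroxyquinone oxidation level.

Key step: step 7

Assumption: the target has no stereogenic centre, so "single enantiomer" is read as the single (E)-alkene isomer drawn; that geometry is bought in with myristelaidic acid and never touched.

**Route**

Step 1
Reactants: 1 myristelaidic acid [(E)-tetradec-9-enoic acid]
Product: 2 (E)-tetradec-9-en-1-ol
Conditions: LiAlH4 (1.5 equiv), THF, 0 °C → rt; H2O/15% NaOH work-up
Reagents that add atoms: none
Why: Hydride reduction of a carboxylic acid with LiAlH4 should give the primary alcohol and leaves an isolated, non-conjugated E-alkene untouched.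

Step 2
Reactants: 2 (E)-tetradec-9-en-1-ol
Product: 3 (E)-14-bromotetradec-5-ene [(E)-1-bromotetradec-9-ene]
Conditions: CBr4, PPh3, CH2Cl2, 0 °C → rt
Reagents that add atoms: carbon tetrabromide, BrC(Br)(Br)Br
Why: The Appel reaction converts the primary alcohol into the bromide by SN2 displacement of an oxyphosphonium group under neutral conditions that cannot isomerise the alkene.

Step 3
Reactants: 3 (E)-14-bromotetradec-5-ene; 4 1,6-dibromohexane
Product: 6 (E)-20-bromoicos-5-ene [(E)-1-bromoicos-15-ene], via (E)-tetradec-9-enylmagnesium bromide 5 (not isolated)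
Conditions: Mg, THF, 45 °C; then added slowly to 4 (3 equiv), Li2CuCl4 (3 mol%), THF, −10 °C → rt
Reagents that add atoms: none
Why: Copper-catalysed (Kochi-type) cross-coupling of a primary alkyl Grignard reagent with a primary alkyl bromide forms the sp3–sp3 bond, and the threefold excess of dibromide with slow addition of 5 should hold the reaction at mono-substitution.

Step 4
Reactants: 7 methyl 2,2-dimethoxypropanoate
Product: 8 N,2,2-trimethoxy-N-methylpropanamide
Conditions: MeNH(OMe)·HCl (1.5 equiv), i-PrMgCl (3.0 equiv), THF, −20 → 0 °C
Reagents that add atoms: N,O-dimethylhydroxylamine hydrochloride, CNOC.Cl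
Why: Aminolysis of the α-alkoxy-activated ester by the magnesium amide formed in situ is a standard Weinreb amide synthesis, and the dimethyl ketal is inert to these basic conditions.

Step 5
Reactants: 6 (E)-20-bromoicos-5-ene; 8 N,2,2-trimethoxy-N-methylpropanamide
Product: 10 (E)-2,2-dimethoxytricos-18-en-3-one, via (E)-icos-15-enylmagnesium bromide 9 (not isolated)
Conditions: Mg, THF, 45 °C; then 8 (1.2 equiv), THF, 0 °C → rt; aq. NH4Cl
Reagents that add atoms: none
Why: In the Weinreb ketone synthesis the five-membered magnesium chelate of the tetrahedral adduct survives until work-up, so the Grignard reagent should add only once and deliver the α-ketal ketone.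

Step 6
Reactants: 10 (E)-2,2-dimethoxytricos-18-en-3-one
Product: 11 (E)-tricos-18-ene-2,3-dione
Conditions: 2 M aq. HCl, THF, 45 °C
Reagents that add atoms: water, O
Why: Acid-catalysed ketal hydrolysis unmasks the second carbonyl group, and dilute aqueous acid does not protonate or isomerise an isolated 1,2-disubstituted alkene.

Step 7
Reactants: 11 (E)-tricos-18-ene-2,3-dione; 12 diethyl oxalate
Product: 16 2,5-dihydroxy-3-[(E)-nonadec-14-enyl]cyclohexa-2,5-diene-1,4-dione (target), via lithium (18E)-3-oxotricosa-1,18-dien-2-olate 13 (not isolated), via ethyl (E)-2,4,5-trioxopentacos-20-enoate 14 (not isolated), via dipotassium 2-[(E)-nonadec-14-enyl]-3,6-dioxocyclohexa-1,4-diene-1,4-diolate 15 (not isolated)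
Conditions: LiHMDS (1.1 equiv), THF, −78 °C, slow addition of 11; transfer into 12 (1.3 equiv), THF, −78 → 0 °C; then KOtBu (2.5 equiv), t-BuOH/THF, 50 °C, Ar; then 2 M HCl to pH 1
Reagents that add atoms: none
Why: Proposed new method: enolate 13, pre-formed mainly on the C1 methyl of 11, is C-acylated by one ester group of 12 (crossed Claisen, ring bond C6–C5) and rests as the β-diketonate of 14; KOtBu then reversibly deprotonates the remaining α-CH2 (C4 of 11, ring C3), whose carbon attacks the second, now intramolecular ester carbon (Dieckmann, ring bond C3–C4), ethoxide leaves, and the resulting 3-alkylcyclohexane-1,2,4,5-tetraone is deprotonated twice to the quinonoid dianion 15, which acid converts into 16. The closest known reaction types are the crossed Claisen condensation of methyl ketone enolates with dialkyl oxalates and the Claisen–Dieckmann annulation of dialkyl ketones with oxalate to cyclopentane-1,2,4-triones; new here is a 1,2-diketone as the four-carbon partner, so that the ring emerges six-membered and already at the dihydroxyquinone oxidation level. The only ring closes in a 6-(enolendo)-exo-trig Dieckmann mode, whereas aldol attack of the same carbon on the C2 ketone of 14 (ring C5) would be a disfavoured 5-(enolendo)-exo-trig closure onto a carbonyl that is in any case masked as the diketonate. No stereocentre is created, and the remote E-alkene is inert to amide and alkoxide bases. The step needs C- over O-acylation and cross- over self-condensation: enol esters or lactones from O-acylation are reopened by alkoxide while the C-acylated product is withdrawn as the doubly deprotonated, strongly stabilised 15, self-aldol is suppressed by forming 13 completely by inverse addition before it meets any electrophile other than the non-enolisable oxalate, and regiochemistry is moot because oxalate is symmetric, so acylation of either α-carbon first leads to the same ring. Potassium tert-butoxide in t-BuOH/THF is chosen for the closure because it loosens the lithium chelate that holds the diketonate of 14 in the extended W shape and lets it reach the U-shaped rotamer from which ring C3 and C4 can bond.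

**Compound list**
1 | myristelaidic acid, (E)-tetradec-9-enoic acid | CCCC/C=C/CCCCCCCC(=O)O | starting material
2 | (E)-tetradec-9-en-1-ol | CCCC/C=C/CCCCCCCCO | intermediate
3 | (E)-14-bromotetradec-5-ene [(E)-1-bromotetradec-9-ene] | CCCC/C=C/CCCCCCCCBr | intermediate
4 | 1,6-dibromohexane | BrCCCCCCBr | starting material
5 | (E)-tetradec-9-enylmagnesium bromide | CCCC/C=C/CCCCCCCC[Mg]Br | intermediate (not isolated)
6 | (E)-20-bromoicos-5-ene [(E)-1-bromoicos-15-ene] | CCCC/C=C/CCCCCCCCCCCCCCBr | intermediate
7 | methyl 2,2-dimethoxypropanoate | COC(=O)C(C)(OC)OC | starting material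
8 | N,2,2-trimethoxy-N-methylpropanamide | CON(C)C(=O)C(C)(OC)OC | intermediate
9 | (E)-icos-15-enylmagnesium bromide | CCCC/C=C/CCCCCCCCCCCCCC[Mg]Br | intermediate (not isolated)
10 | (E)-2,2-dimethoxytricos-18-en-3-one | CCCC/C=C/CCCCCCCCCCCCCCC(=O)C(C)(OC)OC | intermediate
11 | (E)-tricos-18-ene-2,3-dione | CCCC/C=C/CCCCCCCCCCCCCCC(=O)C(C)=O | intermediate (key-step precursor)
12 | diethyl oxalate | CCOC(=O)C(=O)OCC | starting material
13 | lithium (18E)-3-oxotricosa-1,18-dien-2-olate (kinetic enolate of 11) | CCCC/C=C/CCCCCCCCCCCCCCC(=O)C(=C)[O-].[Li+] | intermediate (not isolated)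
14 | ethyl (E)-2,4,5-trioxopentacos-20-enoate (present as its enolate) | CCCC/C=C/CCCCCCCCCCCCCCC(=O)C(=O)CC(=O)C(=O)OCC | intermediate (not isolated)
15 | dipotassium 2-[(E)-nonadec-14-enyl]-3,6-dioxocyclohexa-1,4-diene-1,4-diolate (dianion of the target; mixed Li/K counter-ions in the flask) | CCCC/C=C/CCCCCCCCCCCCCC1=C([O-])C(=O)C=C([O-])C1=O.[K+].[K+] | intermediate (not isolated)
16 | 2,5-dihydroxy-3-[(E)-nonadec-14-enyl]cyclohexa-2,5-diene-1,4-dione | CCCC/C=C/CCCCCCCCCCCCCC1=C(O)C(=O)C=C(O)C1=O | target

**Step count**
Total: 7 steps. Longest linear sequence: 6 steps (1 → 2 → 3 → 5 → 6 → 7); step 4 is a one-step branch.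

**Steps most likely to fail**

1. Step 7 (labelled as a proposed new method). Possible failures are:
   - self-aldol condensation of the diketone enolate before it is acylated;
   - over-acylation of the product dianion at C6 by surplus oxalate;
   - stalling at the acyclic stage, because the chelated diketonate does not reach the rotamer needed for ring closure.

   Fallback, by known chemistry, sets out from Grignard reagent 5 (made from 3 as in step 3) and returns at target 16. Reagent 5 is coupled under the same copper catalysis with excess 1,5-dibromopentane to give (E)-1-bromononadec-14-ene F1. 1,2,4,5-Tetramethoxybenzene is deprotonated with n-BuLi (THF/TMEDA) to (2,3,5,6-tetramethoxyphenyl)lithium F2, which is alkylated by F1 to give 1,2,4,5-tetramethoxy-3-[(E)-nonadec-14-enyl]benzene F3. Oxidative demethylation with ceric ammonium nitrate (MeCN/H2O, 0 °C) should give 2,5-dimethoxy-3-[(E)-nonadec-14-enyl]cyclohexa-2,5-diene-1,4-dione F4. Hydrolysis of its two vinylogous ester methoxy groups (aq. NaOH, EtOH, then HCl) gives 16.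

2. Step 5. Addition of the long-chain Grignard reagent to the α-quaternary, ketal-flanked Weinreb carbonyl may be slow. That would allow Wurtz-type homocoupling during reagent formation and base-induced N–O cleavage of the amide to compete.

   Fallback sets out from Grignard reagent 9 (from 6) and returns at dione 11, bypassing 8 and 10. Reagent 9 is added to 1,4-dimethylpiperazine-2,3-dione (THF, −78 → 0 °C) to give the mono-adduct 3-hydroxy-3-[(E)-icos-15-enyl]-1,4-dimethylpiperazin-2-one F5, held as its magnesium alkoxide. MeLi is then added to the remaining amide carbonyl to give 2-[(E)-icos-15-enyl]-1,3,4-trimethylpiperazine-2,3-diol F6 as its dialkoxide. Aqueous HCl hydrolyses both hemiaminals to give 11.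

3. Step 3. Statistical substitution at both ends of the dibromide and homocoupling of the Grignard reagent may erode the mono-coupled bromide, and the apolar by-products may be hard to separate.

   Fallback sets out from Grignard reagent 5 (from 3) and returns at 6. Reagent 5 is coupled (Li2CuCl4 cat., THF) with the differentiated C6 unit 2-(6-bromohexoxy)oxane (commercial THP ether of 6-bromohexan-1-ol) to give 2-[(E)-icos-15-enoxy]oxane F7. PPTS in MeOH removes the acetal to give (E)-icos-15-en-1-ol F8. CBr4/PPh3 as in step 2 gives 6.

**Further compounds**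
F1 | step 7 | (E)-1-bromononadec-14-ene [(E)-19-bromononadec-5-ene] | CCCC/C=C/CCCCCCCCCCCCCBr
F2 | step 7 | (2,3,5,6-tetramethoxyphenyl)lithium | [Li]c1c(OC)c(OC)cc(OC)c1OC
F3 | step 7 | 1,2,4,5-tetramethoxy-3-[(E)-nonadec-14-enyl]benzene | CCCC/C=C/CCCCCCCCCCCCCc1c(OC)c(OC)cc(OC)c1OC
F4 | step 7 | 2,5-dimethoxy-3-[(E)-nonadec-14-enyl]cyclohexa-2,5-diene-1,4-dione | CCCC/C=C/CCCCCCCCCCCCCC1=C(OC)C(=O)C=C(OC)C1=O
F5 | step 5 | 3-hydroxy-3-[(E)-icos-15-enyl]-1,4-dimethylpiperazin-2-one (as its magnesium alkoxide) | CCCC/C=C/CCCCCCCCCCCCCCC1(O)N(C)CCN(C)C1=O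
F6 | step 5 | 2-[(E)-icos-15-enyl]-1,3,4-trimethylpiperazine-2,3-diol (as its dialkoxide) | CCCC/C=C/CCCCCCCCCCCCCCC1(O)N(C)CCN(C)C1(C)O
F7 | step 3 | 2-[(E)-icos-15-enoxy]oxane | CCCC/C=C/CCCCCCCCCCCCCCOC1CCCCO1
F8 | step 3 | (E)-icos-15-en-1-ol | CCCC/C=C/CCCCCCCCCCCCCCO
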